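**Plan**
1. The target is the meso, trans,trans-3,3'-biflavanone: two mirror-related 7,4'-dihydroxyflavanone halves joined C3–C3'. The retrosynthesis first removes four O-benzyl groups, then cuts both pyranone C2–C3 bonds in one operation, then the central C3–C3' bond, then the aryl O–CH2 ether bond.
2. Forward: a 2-hydroxyacetophenone is O-alkylated with a 4-(benzyloxy)benzyl chloride (its CH2 becomes C2, its ring becomes ring B). CuCl2 enolate homocoupling joins the chain at C3–C3'. One DDQ operation closes both pyranone rings, and hydrogenolysis frees the phenols.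
3. Enabling feature: C2 of each pyranone ring is a benzylic CH between ring oxygen O1 and the para-oxygenated ring B, so hydride loss from the corresponding ArO–CH2–Ar ether gives a doubly stabilised cation. C3 is the enolisable α-carbon of the C4 aryl ketone, ortho to O1 on ring A. The mirror symmetry allows the same event on both halves of one 1,4-diketone.
4. Stereochemistry: the target is achiral, so only relative configuration is needed. 2,3-trans in each ring should come from half-chair closure (it is also the thermodynamic arrangement). The meso relation should be relayed from C3 of the first ring to C3' by allylic 1,3-strain in the second closure.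

Key step: step 3

Remark on the chemistry: the two halves of the target are (2S,3R) and (2'R,3'S), so the compound is meso; no absolute stereocontrol is needed and chiral intermediates are racemic.

**Step 1**
Reactants: 1 1-[4-(benzyloxy)-2-hydroxyphenyl]ethan-1-one; 2 1-(benzyloxy)-4-(chloromethyl)benzene
Product: 3 1-[4-(benzyloxy)-2-{[4-(benzyloxy)phenyl]methoxy}phenyl]ethan-1-one
Conditions: K2CO3, KI (cat.), DMF, 70 °C
Reagents that add atoms: none
Why: Williamson ether synthesis, in which the potassium phenoxide of the only free (chelated) hydroxyl of 1 displaces chloride from the benzylic chloride under iodide catalysis; no stereocentre is formed.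

**Step 2**
Reactants: 3 1-[4-(benzyloxy)-2-{[4-(benzyloxy)phenyl]methoxy}phenyl]ethan-1-one (two molecules)
Product: 5 1,4-bis[4-(benzyloxy)-2-{[4-(benzyloxy)phenyl]methoxy}phenyl]butane-1,4-dione, via lithium enolate 4 (not isolated)
Conditions: LiN(iPr)2 (LDA), THF, −78 °C; then CuCl2, DMF, −78 °C to rt
Reagents that add atoms: none
Why: Oxidative enolate homocoupling, in which CuCl2 oxidises the kinetic lithium enolate of the methyl ketone and the α-carbons join to give the 1,4-diketone (the C3–C3' bond); no stereocentre is formed and the benzyl ethers should be inert to the amide base at −78 °C.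

**Step 3**
Reactants: 5 1,4-bis[4-(benzyloxy)-2-{[4-(benzyloxy)phenyl]methoxy}phenyl]butane-1,4-dione
Product: 7 meso-(2S,3R,2'R,3'S)-7,7'-bis(benzyloxy)-2,2'-bis[4-(benzyloxy)phenyl]-[3,3'-bichromane]-4,4'-dione, via mono-cyclised trans-flavanone 6 (not isolated)
Conditions: DDQ (2.4 equiv), 2,6-dichloropyridine, LiClO4, 4 Å MS, ClCH2CH2Cl, rt to 45 °C
Reagents that add atoms: none
Why: Proposed new method: DDQ should remove hydride (electron transfer, then hydrogen-atom loss) from the O–CH2 of each 4-(benzyloxy)benzyl aryl ether to give an O-aryl oxocarbenium ion stabilised by the para-oxygenated ring B; the ortho ketone oxygen should capture this ion and lose its α-proton to give a (Z)-enol or enol acetal, whose carbon C3 then bonds to C2 (Prins/Mukaiyama-type closure, Petasis–Ferrier-like return), once on each half. The closest known reaction types are the DDQ-mediated oxidative cyclisation of benzylic alkyl ethers carrying enol acetates to 2-aryl-tetrahydropyran-4-ones and the DDQ cross-dehydrogenative coupling of benzyl ethers with simple ketones; new here are the aryl ether oxygen, the free ketone as nucleophile and the twofold use on a 1,4-diketone. Each pyranone ring closes in a 6-(enolendo)-endo-trig mode. In the first ring C2 and C3 should come out trans through a half-chair transition state in which the (E)-oxocarbenium places ring B equatorial and the (Z)-enol places the C3 substituent equatorial, and C3 stays correctable by enolisation. In the second ring C2' and C3' should be set trans in the same way, while the face of C3' is chosen by the existing C3 centre: with C3–H eclipsing the enol double bond (allylic 1,3-strain) the cation should attack anti to C2 and its ring B, which gives the meso (2S,3R,2'R,3'S) array. The step needs oxidation of the two O–CH2 groups on para-alkoxy rings in preference to the two plain benzyl ethers and no further oxidation of the product, which should be secured by the lower oxidation potential of the 4-alkoxybenzyl rings, by the molecular sieves that keep water from the cation, and by the C4 carbonyl that deactivates the product C2–H toward hydride loss.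

**Step 4**
Reactants: 7 meso-(2S,3R,2'R,3'S)-7,7'-bis(benzyloxy)-2,2'-bis[4-(benzyloxy)phenyl]-[3,3'-bichromane]-4,4'-dione
Product: 8 meso-(2S,3R,2'R,3'S)-7,7'-dihydroxy-2,2'-bis(4-hydroxyphenyl)-[3,3'-bichromane]-4,4'-dione
Conditions: H2 (1 atm), Pd/C, THF/MeOH, rt
Reagents that add atoms: none
Why: Catalytic hydrogenolysis of the four benzyl aryl ethers over Pd/C under neutral conditions should free the four phenols without enolising C3 or opening the pyranone rings, so the four stereocentres are not touched.

**Compound list**
1 | 1-[4-(benzyloxy)-2-hydroxyphenyl]ethan-1-one | CC(=O)c1ccc(OCc2ccccc2)cc1O | starting material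
2 | 1-(benzyloxy)-4-(chloromethyl)benzene (4-(benzyloxy)benzyl chloride) | ClCc1ccc(OCc2ccccc2)cc1 | starting material
3 | 1-[4-(benzyloxy)-2-{[4-(benzyloxy)phenyl]methoxy}phenyl]ethan-1-one | CC(=O)c1ccc(OCc2ccccc2)cc1OCc1ccc(OCc2ccccc2)cc1 | intermediate
4 | lithium 1-[4-(benzyloxy)-2-{[4-(benzyloxy)phenyl]methoxy}phenyl]ethen-1-olate (lithium enolate of 3) | C=C(O[Li])c1ccc(OCc2ccccc2)cc1OCc1ccc(OCc2ccccc2)cc1 | intermediate
5 | 1,4-bis[4-(benzyloxy)-2-{[4-(benzyloxy)phenyl]methoxy}phenyl]butane-1,4-dione | O=C(CCC(=O)c1ccc(OCc2ccccc2)cc1OCc1ccc(OCc2ccccc2)cc1)c1ccc(OCc2ccccc2)cc1OCc1ccc(OCc2ccccc2)cc1 | intermediate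
6 | rac-(2S,3R)-7-(benzyloxy)-2-[4-(benzyloxy)phenyl]-3-{2-[4-(benzyloxy)-2-{[4-(benzyloxy)phenyl]methoxy}phenyl]-2-oxoethyl}chroman-4-one (2,3-trans; racemic, one enantiomer drawn) | O=C1c2ccc(OCc3ccccc3)cc2O[C@H](c2ccc(OCc3ccccc3)cc2)[C@H]1CC(=O)c1ccc(OCc2ccccc2)cc1OCc1ccc(OCc2ccccc2)cc1 | intermediate
7 | meso-(2S,3R,2'R,3'S)-7,7'-bis(benzyloxy)-2,2'-bis[4-(benzyloxy)phenyl]-[3,3'-bichromane]-4,4'-dione | O=C1c2ccc(OCc3ccccc3)cc2O[C@H](c2ccc(OCc3ccccc3)cc2)[C@H]1[C@@H]1C(=O)c2ccc(OCc3ccccc3)cc2O[C@H]1c1ccc(OCc2ccccc2)cc1 | intermediate
8 | meso-(2S,3R,2'R,3'S)-7,7'-dihydroxy-2,2'-bis(4-hydroxyphenyl)-[3,3'-bichromane]-4,4'-dione | O=C1c2ccc(O)cc2O[C@H](c2ccc(O)cc2)[C@H]1[C@@H]1C(=O)c2ccc(O)cc2O[C@H]1c1ccc(O)cc1 | target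

**Total step count:** 4
**Longest linear sequence:** 4 steps

**Steps most likely to fail**

Step 3. Capture of the O-aryl oxocarbenium ion by the ketone enol may be slower than its loss to traces of water, and facial selectivity in the second ring closure may be poor, giving the C2-symmetric trans,trans diastereomer beside the meso one. The fallback uses known chemistry and closes the pyranone rings at the O1–C2 bond instead. It sets out from 5: DDQ in wet CH2Cl2 (pH 7 buffer, rt) should cleave both 4-(benzyloxy)benzyl ethers oxidatively to give 1,4-bis[4-(benzyloxy)-2-hydroxyphenyl]butane-1,4-dione F1. A twofold Claisen–Schmidt condensation of F1 with commercial 4-(benzyloxy)benzaldehyde (KOH, EtOH, rt) should give (2E,3E)-2,3-bis{[4-(benzyloxy)phenyl]methylidene}-1,4-bis[4-(benzyloxy)-2-hydroxyphenyl]butane-1,4-dione F2. Twofold oxa-Michael closure of F2 under equilibrating conditions (NaOAc, EtOH, reflux) should give the 2,3-trans rings, and the meso isomer would be separated from the C2-symmetric one by crystallisation or chromatography. The fallback comes back to the route at 7.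

Step 2. The oxidative coupling may give α-chlorination of the enolate or stop through proton transfer between enolate and product. The fallback replaces it by an ionic alkylation and sets out from 3. Silylation (TMSOTf, Et3N, CH2Cl2, 0 °C) should give {1-[4-(benzyloxy)-2-{[4-(benzyloxy)phenyl]methoxy}phenyl]ethenyl}oxy(trimethyl)silane F3. Bromination of F3 with NBS (THF, 0 °C) should give 2-bromo-1-[4-(benzyloxy)-2-{[4-(benzyloxy)phenyl]methoxy}phenyl]ethan-1-one F4. Alkylation of lithium enolate 4 (from a second portion of 3, LiN(iPr)2, THF, −78 °C) with F4 should give the 1,4-diketone. The fallback comes back to the route at 5.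

Step 4. Hydrogenolysis may also open the benzylic C2–O1 bond of the pyranone rings or reduce the ketones once the para-hydroxyl groups are free. The fallback is a non-reductive Lewis-acid debenzylation and sets out from 7: BCl3 with pentamethylbenzene as cation scavenger (CH2Cl2, −78 °C) should remove the four benzyl groups. It comes back to the route at 8 and makes no new compound (F0).

**Further compounds**
F1 | step 3 | 1,4-bis[4-(benzyloxy)-2-hydroxyphenyl]butane-1,4-dione | O=C(CCC(=O)c1ccc(OCc2ccccc2)cc1O)c1ccc(OCc2ccccc2)cc1O
F2 | step 3 | (2E,3E)-2,3-bis{[4-(benzyloxy)phenyl]methylidene}-1,4-bis[4-(benzyloxy)-2-hydroxyphenyl]butane-1,4-dione | O=C(c1ccc(OCc2ccccc2)cc1O)/C(=C/c1ccc(OCc2ccccc2)cc1)/C(=C\c1ccc(OCc2ccccc2)cc1)C(=O)c1ccc(OCc2ccccc2)cc1O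
F3 | step 2 | {1-[4-(benzyloxy)-2-{[4-(benzyloxy)phenyl]methoxy}phenyl]ethenyl}oxy(trimethyl)silane | C=C(O[Si](C)(C)C)c1ccc(OCc2ccccc2)cc1OCc1ccc(OCc2ccccc2)cc1
F4 | step 2 | 2-bromo-1-[4-(benzyloxy)-2-{[4-(benzyloxy)phenyl]methoxy}phenyl]ethan-1-one | BrCC(=O)c1ccc(OCc2ccccc2)cc1OCc1ccc(OCc2ccccc2)cc1
F0 | step 4 | none | none
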